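**Assumption:** the SMILES is taken as the full definition of the target (maklamicin); labels C1–C32 follow the order of the carbon atoms in that SMILES; the carbinol centre C29 is carried as an epimer mixture until it is oxidised.

## Retrosynthetic overview

1. The target is an 11-membered carbocycle spanning a trans-decalin (C2 methyl axial), a cyclohexene and a 3-acyl spirotetronate.
2. Last ring: C12=C13 by ring-closing metathesis, then desilylation; before it the tetronate ring from a γ-hydroxy ynone and CO2.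
3. Key bond C25–C28: the propargylic alkoxide/acetylide dianion of the decalin (a d3, homoenolate-type equivalent of the ynone, nucleophilic at C28) adds to the α-quaternary cyclohexenone 31 and sets the spiro centre.
4. Decalin rings A and B together: catalyst-controlled intramolecular Diels–Alder of a 6-methylidene trienal (from myrcene and (R)-Roche ester), then hydrogenation from the equatorial face for the axial methyl.
5. Cyclohexenone: yeast desymmetrisation of 2-allyl-2-methylcyclohexane-1,3-dione, Baylis–Hillman, Luche, Carroll, CBS. Ring order: A/B and cyclohexene separately, then tetronate, then macrocycle.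

## Route

### Decalin fragment (steps 1–13)

Step 1
Reactants: 1 β-myrcene
Product: 2 γ-geraniol (7-methyl-3-methylideneoct-6-en-1-ol)
Conditions: 9-BBN, THF, 0 °C → rt; then NaOH, H2O2, 0 °C
Reagents that add atoms: hydrogen peroxide OO
Why: Brown hydroboration–oxidation; 9-BBN adds anti-Markovnikov to the monosubstituted terminus of the 2-substituted diene much faster than to the 1,1-disubstituted or trisubstituted alkene.

Step 2
Reactants: 2 γ-geraniol
Product: 3 5-[(7-methyl-3-methylideneoct-6-en-1-yl)sulfanyl]-1-phenyl-1H-tetrazole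
Conditions: 1-phenyl-1H-tetrazole-5-thiol, PPh3, DIAD, THF, 0 °C → rt
Reagents that add atoms: 1-phenyl-1H-tetrazole-5-thiol Sc1nnnn1-c1ccccc1
Why: Mitsunobu thioetherification of the unhindered primary alcohol installs the Julia–Kocienski heteroaryl sulfide.

Step 3
Reactants: 3 tetrazolyl sulfide
Product: 4 5-[(7-methyl-3-methylideneoct-6-en-1-yl)sulfonyl]-1-phenyl-1H-tetrazole
Conditions: (NH4)6Mo7O24·4H2O (10 mol %), 30% H2O2, EtOH, 0 °C → rt
Reagents that add atoms: hydrogen peroxide OO
Why: Molybdate-catalysed peroxide oxidation takes sulfide to sulfone faster than it epoxidises the alkenes (chemoselective S-oxidation).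

Step 4
Reactants: 5 methyl (R)-3-hydroxy-2-methylpropanoate ((R)-Roche ester)
Product: 6 methyl (R)-3-[(tert-butyldimethylsilyl)oxy]-2-methylpropanoate
Conditions: TBSCl, imidazole, DMF, rt
Reagents that add atoms: tert-butyldimethylsilyl chloride CC(C)(C)[Si](C)(C)Cl
Why: Standard silylation of the primary alcohol; the stereocentre (later C10) comes from the chiral pool and is not touched.

Step 5
Reactants: 6 silyl ether ester
Product: 7 (R)-3-[(tert-butyldimethylsilyl)oxy]-2-methylpropanal
Conditions: i-Bu2AlH (1.05 equiv), CH2Cl2, −78 °C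
Reagents that add atoms: none
Why: Half-reduction of the ester through the stable tetrahedral aluminate at −78 °C gives the α-chiral aldehyde without epimerisation.

Step 6
Reactants: 7 aldehyde
Product: 8 (2E,4S)-5-[(tert-butyldimethylsilyl)oxy]-4-methylpent-2-enal
Conditions: Ph3P=CHCHO, toluene, 80 °C
Reagents that add atoms: (triphenylphosphoranylidene)acetaldehyde O=CC=P(c1ccccc1)(c1ccccc1)c1ccccc1
Why: Wittig olefination with the stabilised ylide gives the (E)-enal under neutral conditions that do not epimerise the α-centre.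

Step 7
Reactants: 4 sulfone; 8 enal
Product: 9 tert-butyl{[(2S,3E,5E)-2,12-dimethyl-8-methylidenetrideca-3,5,11-trien-1-yl]oxy}dimethylsilane
Conditions: 4, KN(SiMe3)2, DME, −60 °C; then 8, −60 °C → rt
Reagents that add atoms: none
Why: Julia–Kocienski olefination (addition, Smiles rearrangement, anti-elimination) forms C6=C7 E-selectively and completes the (E,E)-diene; any minor Z isomer is removed here.

Step 8
Reactants: 9 tetraene
Product: 11 (2E,8E,10E,12S)-13-[(tert-butyldimethylsilyl)oxy]-2,12-dimethyl-6-methylidenetrideca-2,8,10-trienal, via trienol 10 (not isolated)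
Conditions: SeO2 (0.3 equiv), t-BuOOH, salicylic acid (cat.), CH2Cl2, 0 °C → rt; then MnO2, CH2Cl2, rt
Reagents that add atoms: tert-butyl hydroperoxide CC(C)(C)OO
Why: Riley–Sharpless allylic oxidation (ene reaction then [2,3]-shift) attacks the most electron-rich trisubstituted alkene at its (E)-methyl group, and MnO2 takes the allylic alcohol on to the (E)-2-methylenal.

Step 9
Reactants: 11 trienal
Product: 12 (1S,2S,4aS,8aR)-2-[(2S)-1-[(tert-butyldimethylsilyl)oxy]propan-2-yl]-1-methyl-6-methylidene-1,2,4a,5,6,7,8,8a-octahydronaphthalene-1-carbaldehyde (trans-fused)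
Conditions: (S)-o-tolyl-CBS-oxazaborolidine (20 mol %), Tf2NH (18 mol %), CH2Cl2, −78 → −40 °C
Reagents that add atoms: none
Why: Intramolecular Diels–Alder reaction of the oxazaborolidinium-activated enal through the formyl-endo, chair-tether transition state gives the trans-fused decalin with C5, C6, C9 and C30 in the required relative sense from the E dienophile and E,E diene, the catalyst antipode (chosen by the Corey formyl C–H···O model for attack on the Cα-Re face) overrides the weak bias of C10, and C2 is kept sp2 so that no tether stereocentre forces the methyl equatorial.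

Step 10
Reactants: 12 methylidene decalin aldehyde
Product: 13 (1S,2S,4aS,6S,8aR)-2-[(2S)-1-[(tert-butyldimethylsilyl)oxy]propan-2-yl]-1,6-dimethyl-1,2,4a,5,6,7,8,8a-octahydronaphthalene-1-carbaldehyde (6-methyl axial)
Conditions: H2 (1 atm), RhCl(PPh3)3 (5 mol %), benzene, rt
Reagents that add atoms: none
Why: Homogeneous hydrogenation reduces only the unhindered 1,1-disubstituted exocyclic alkene and delivers hydrogen to C2 from the equatorial side, away from the syn-axial hydrogens on C4 and C6, which sets the axial methyl (about 4:1 expected, minor epimer removed by chromatography).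

Step 11
Reactants: 13 silyl ether aldehyde
Product: 14 (1S,2S,4aS,6S,8aR)-2-[(2S)-1-hydroxypropan-2-yl]-1,6-dimethyl-1,2,4a,5,6,7,8,8a-octahydronaphthalene-1-carbaldehyde
Conditions: TBAF, AcOH, THF, 0 °C → rt
Reagents that add atoms: none
Why: Fluoride-mediated desilylation; the aldehyde sits on a quaternary carbon and cannot enolise.

Step 12
Reactants: 14 hydroxy aldehyde
Product: 15 (1S,2S,4aS,6S,8aR)-1,6-dimethyl-2-[(2S)-1-oxopropan-2-yl]-1,2,4a,5,6,7,8,8a-octahydronaphthalene-1-carbaldehyde
Conditions: Dess–Martin periodinane, NaHCO3, CH2Cl2, 0 °C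
Reagents that add atoms: none
Why: Buffered Dess–Martin oxidation gives the α-branched aldehyde without epimerising C10.

Step 13
Reactants: 15 dialdehyde
Product: 16 (1S,2S,4aS,6S,8aR)-2-[(2R)-but-3-en-2-yl]-1,6-dimethyl-1,2,4a,5,6,7,8,8a-octahydronaphthalene-1-carbaldehyde
Conditions: Ph3PCH3Br (1.05 equiv), KN(SiMe3)2, THF, −78 → −20 °C
Reagents that add atoms: methyltriphenylphosphonium bromide C[P+](c1ccccc1)(c1ccccc1)c1ccccc1.[Br-]
Why: Wittig methylenation with one equivalent of ylide at low temperature takes the α-branched aldehyde in preference to the neopentyl aldehyde on quaternary C30 and gives the C12=C13 vinyl group.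

### Cyclohexenone fragment (steps 14–25)

Step 14
Reactants: 17 2-methylcyclohexane-1,3-dione
Product: 18 2-methyl-2-(prop-2-en-1-yl)cyclohexane-1,3-dione
Conditions: allyl bromide, 1 M NaOH (aq), rt
Reagents that add atoms: allyl bromide C=CCBr
Why: C-Alkylation of the 1,3-dione enolate gives the 2,2-disubstituted dione.

Step 15
Reactants: 18 allyl methyl dione
Product: 19 (2S,3S)-3-hydroxy-2-methyl-2-(prop-2-en-1-yl)cyclohexan-1-one (hydroxyl cis to allyl)
Conditions: baker's yeast (Saccharomyces cerevisiae), sucrose, H2O, 30 °C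
Reagents that add atoms: none
Why: Enzymatic desymmetrising reduction of one enantiotopic carbonyl from the face anti to the allyl group sets quaternary C15 and the temporary carbinol C25.

Step 16
Reactants: 19 hydroxy ketone
Product: 20 (1S,2S)-2-methyl-3-oxo-2-(prop-2-en-1-yl)cyclohexyl acetate
Conditions: Ac2O, pyridine, DMAP (cat.), CH2Cl2, rt
Reagents that add atoms: acetic anhydride CC(=O)OC(C)=O
Why: Acetylation protects the future C25 ketone with a group orthogonal to the silyl ethers.

Step 17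
Reactants: 20 keto acetate
Product: 21 (1S,6S)-6-methyl-5-oxo-6-(prop-2-en-1-yl)cyclohex-3-en-1-yl acetate
Conditions: IBX (2 equiv), DMSO/fluorobenzene, 70 °C
Reagents that add atoms: none
Why: IBX dehydrogenation of the ketone, which has only one enolisable side, gives the enone C17(=O)–C18=C20.

Step 18
Reactants: 21 enone
Product: 22 (1S,6S)-4-(hydroxymethyl)-6-methyl-5-oxo-6-(prop-2-en-1-yl)cyclohex-3-en-1-yl acetate
Conditions: 37% aq HCHO, DMAP (20 mol %), THF/H2O, rt
Reagents that add atoms: formaldehyde C=O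
Why: Morita–Baylis–Hillman reaction (conjugate addition of DMAP, aldol, elimination) installs C19 on the enone α-carbon C18.

Step 19
Reactants: 22 hydroxymethyl enone
Product: 23 (1S,6S)-4-{[(tert-butyldimethylsilyl)oxy]methyl}-6-methyl-5-oxo-6-(prop-2-en-1-yl)cyclohex-3-en-1-yl acetate
Conditions: TBSCl, imidazole, CH2Cl2, rt
Reagents that add atoms: tert-butyldimethylsilyl chloride CC(C)(C)[Si](C)(C)Cl
Why: Silylation of the primary allylic alcohol.

Step 20
Reactants: 23 silyloxymethyl enone
Product: 24 cyclohexenyl acetate with the C17 hydroxyl cis to both the allyl group and the acetate (all-cis; SMILES)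
Conditions: NaBH4, CeCl3·7H2O, MeOH, −40 °C
Reagents that add atoms: none
Why: Luche 1,2-reduction delivers hydride from the methyl-bearing face, anti to the pseudoaxial allyl group in the half-chair with equatorial acetate, so the C17 hydroxyl ends cis to allyl.

Step 21
Reactants: 24 allylic alcohol
Product: 27 methyl ketone with the 2-oxopropyl group on C20 cis to allyl and the alkene at C17=C18, via acetoacetate 25 (not isolated), via keto acid 26 (not isolated)
Conditions: 2,2,6-trimethyl-4H-1,3-dioxin-4-one, xylene, 140 °C; then 1,2-dichlorobenzene, 190 °C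
Reagents that add atoms: 2,2,6-trimethyl-4H-1,3-dioxin-4-one CC1=CC(=O)OC(C)(C)O1
Why: Carroll rearrangement; the acetoacetate enol undergoes a suprafacial [3,3]-shift that transfers chirality from C17–O to the new C20–C21 bond and moves the alkene to C17=C18, and the keto acid then loses CO2.

Step 22
Reactants: 27 methyl ketone
Product: 28 secondary alcohol with (R)-configured C22 (SMILES)
Conditions: (S)-Me-CBS (20 mol %), catecholborane, toluene, −78 °C
Reagents that add atoms: none
Why: CBS reduction with catecholborane, which spares the alkenes, reduces the methyl ketone under reagent control, the (S)-catalyst giving the (R)-carbinol.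

Step 23
Reactants: 28 alcohol
Product: 29 bis-silyl ether acetate (SMILES)
Conditions: TBSOTf, 2,6-lutidine, CH2Cl2, −78 → 0 °C
Reagents that add atoms: tert-butyldimethylsilyl trifluoromethanesulfonate CC(C)(C)[Si](C)(C)OS(=O)(=O)C(F)(F)F
Why: Silylation of the secondary alcohol.

Step 24
Reactants: 29 bis-silyl ether acetate
Product: 30 cyclohexenol (free C25 hydroxyl; SMILES)
Conditions: K2CO3, MeOH, rt
Reagents that add atoms: none
Why: Mild methanolysis removes the acetate and leaves both silyl ethers.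

Step 25
Reactants: 30 cyclohexenol
Product: 31 (2R,5R)-4-{[(tert-butyldimethylsilyl)oxy]methyl}-5-[(2R)-2-[(tert-butyldimethylsilyl)oxy]propyl]-2-methyl-2-(prop-2-en-1-yl)cyclohex-3-en-1-one
Conditions: Dess–Martin periodinane, NaHCO3, CH2Cl2, rt
Reagents that add atoms: none
Why: Dess–Martin oxidation regenerates the C25 ketone; C15 is quaternary and C20 is not α to it, so no stereocentre is at risk.

### Union and endgame (steps 26–30)

Step 26
Reactants: 16 decalin vinyl aldehyde; 31 cyclohexenone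
Product: 33 diol (tertiary C25 carbinol, secondary propargylic C29 carbinol as epimers), via ynol 32 (not isolated)
Conditions: HC≡CMgBr (1.05 equiv), THF, −78 → 0 °C; n-BuLi (1.1 equiv), −78 °C; CeCl3 (1.5 equiv), −78 °C; then 31 (0.9 equiv), −78 → −40 °C
Reagents that add atoms: ethynylmagnesium bromide C#C[Mg]Br
Why: The alkoxide/acetylide dianion made in the flask is a d3 (homoenolate-type) equivalent of the decalinyl ynone and adds as its cerium acetylide to the enolisable α-quaternary ketone (1,2-addition) axially from the methyl-bearing face, anti to the pseudoaxial allyl group in the half-chair with the C20 chain pseudoequatorial, which puts C28 cis to the C15 methyl and the oxygen cis to allyl as in the target.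

Step 27
Reactants: 33 diol
Product: 34 γ-hydroxy ynone
Conditions: MnO2 (activated), CH2Cl2, rt
Reagents that add atoms: none
Why: MnO2 oxidises the secondary propargylic alcohol to the ynone and cannot touch the tertiary one.

Step 28
Reactants: 34 γ-hydroxy ynone
Product: 36 3-acyl spirotetronic acid (open diene), via alkylidene carbonate 35 (not isolated)
Conditions: CO2 (10 atm), AgOAc (10 mol %), DBU (1.5 equiv), MeCN, rt → 60 °C; then 1 M HCl
Reagents that add atoms: carbon dioxide O=C=O
Why: Silver-catalysed carboxylative cyclisation; the tertiary alkoxide captures CO2 and closes 5-exo-dig onto the silver-activated alkyne, and DBU opens the alkylidene carbonate to a diketone enolate that is C-acylated by the carbonate (1,3 O-to-C acyl shift), leaving C25 untouched.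

Step 29
Reactants: 36 acyl tetronic acid diene
Product: 37 macrocyclic bis-silyl ether (11-membered ring, E C12=C13)
Conditions: second-generation Grubbs catalyst (10 mol %), toluene (1 mM), 80 °C
Reagents that add atoms: none
Why: Ring-closing metathesis of the two terminal alkenes forms the 11-membered ring, the E olefin being the less strained isomer in a ring held by the decalin and the spirotetronate.

Step 30
Reactants: 37 macrocyclic bis-silyl ether
Product: 38 target (maklamicin)
Conditions: HF·pyridine, pyridine/THF, 0 °C → rt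
Reagents that add atoms: none
Why: Fluoride-mediated desilylation removes both silyl ethers and leaves the acid-stable acyl tetronic acid alone.

## Compound list

1 | β-myrcene (7-methyl-3-methylideneocta-1,6-diene) | C=CC(=C)CCC=C(C)C | starting material
2 | γ-geraniol (7-methyl-3-methylideneoct-6-en-1-ol) | OCCC(=C)CCC=C(C)C | intermediate
3 | 5-[(7-methyl-3-methylideneoct-6-en-1-yl)sulfanyl]-1-phenyl-1H-tetrazole | CC(C)=CCCC(=C)CCSc1nnnn1-c1ccccc1 | intermediate
4 | 5-[(7-methyl-3-methylideneoct-6-en-1-yl)sulfonyl]-1-phenyl-1H-tetrazole | CC(C)=CCCC(=C)CCS(=O)(=O)c1nnnn1-c1ccccc1 | intermediate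
5 | methyl (R)-3-hydroxy-2-methylpropanoate | COC(=O)[C@H](C)CO | starting material
6 | methyl (R)-3-[(tert-butyldimethylsilyl)oxy]-2-methylpropanoate | COC(=O)[C@H](C)CO[Si](C)(C)C(C)(C)C | intermediate
7 | (R)-3-[(tert-butyldimethylsilyl)oxy]-2-methylpropanal | O=C[C@H](C)CO[Si](C)(C)C(C)(C)C | intermediate
8 | (2E,4S)-5-[(tert-butyldimethylsilyl)oxy]-4-methylpent-2-enal | O=C/C=C/[C@H](C)CO[Si](C)(C)C(C)(C)C | intermediate
9 | tert-butyl{[(2S,3E,5E)-2,12-dimethyl-8-methylidenetrideca-3,5,11-trien-1-yl]oxy}dimethylsilane | CC(C)=CCCC(=C)C/C=C/C=C/[C@H](C)CO[Si](C)(C)C(C)(C)C | intermediate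
10 | (2E,8E,10E,12S)-13-[(tert-butyldimethylsilyl)oxy]-2,12-dimethyl-6-methylidenetrideca-2,8,10-trien-1-ol | OC/C(C)=C/CCC(=C)C/C=C/C=C/[C@H](C)CO[Si](C)(C)C(C)(C)C | intermediate
11 | (2E,8E,10E,12S)-13-[(tert-butyldimethylsilyl)oxy]-2,12-dimethyl-6-methylidenetrideca-2,8,10-trienal | O=C/C(C)=C/CCC(=C)C/C=C/C=C/[C@H](C)CO[Si](C)(C)C(C)(C)C | intermediate
12 | (1S,2S,4aS,8aR)-2-[(2S)-1-[(tert-butyldimethylsilyl)oxy]propan-2-yl]-1-methyl-6-methylidene-1,2,4a,5,6,7,8,8a-octahydronaphthalene-1-carbaldehyde | O=C[C@@]1(C)[C@@H]2CCC(=C)C[C@H]2C=C[C@H]1[C@H](C)CO[Si](C)(C)C(C)(C)C | intermediate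
13 | (1S,2S,4aS,6S,8aR)-2-[(2S)-1-[(tert-butyldimethylsilyl)oxy]propan-2-yl]-1,6-dimethyl-1,2,4a,5,6,7,8,8a-octahydronaphthalene-1-carbaldehyde | O=C[C@@]1(C)[C@@H]2CC[C@H](C)C[C@H]2C=C[C@H]1[C@H](C)CO[Si](C)(C)C(C)(C)C | intermediate
14 | (1S,2S,4aS,6S,8aR)-2-[(2S)-1-hydroxypropan-2-yl]-1,6-dimethyl-1,2,4a,5,6,7,8,8a-octahydronaphthalene-1-carbaldehyde | O=C[C@@]1(C)[C@@H]2CC[C@H](C)C[C@H]2C=C[C@H]1[C@H](C)CO | intermediate
15 | (1S,2S,4aS,6S,8aR)-1,6-dimethyl-2-[(2S)-1-oxopropan-2-yl]-1,2,4a,5,6,7,8,8a-octahydronaphthalene-1-carbaldehyde | O=C[C@@]1(C)[C@@H]2CC[C@H](C)C[C@H]2C=C[C@H]1[C@H](C)C=O | intermediate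
16 | (1S,2S,4aS,6S,8aR)-2-[(2R)-but-3-en-2-yl]-1,6-dimethyl-1,2,4a,5,6,7,8,8a-octahydronaphthalene-1-carbaldehyde | O=C[C@@]1(C)[C@@H]2CC[C@H](C)C[C@H]2C=C[C@H]1[C@H](C)C=C | intermediate
17 | 2-methylcyclohexane-1,3-dione | CC1C(=O)CCCC1=O | starting material
18 | 2-methyl-2-(prop-2-en-1-yl)cyclohexane-1,3-dione | C=CCC1(C)C(=O)CCCC1=O | intermediate
19 | (2S,3S)-3-hydroxy-2-methyl-2-(prop-2-en-1-yl)cyclohexan-1-one | C=CC[C@]1(C)C(=O)CCC[C@@H]1O | intermediate
20 | (1S,2S)-2-methyl-3-oxo-2-(prop-2-en-1-yl)cyclohexyl acetate | C=CC[C@]1(C)C(=O)CCC[C@@H]1OC(C)=O | intermediate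
21 | (1S,6S)-6-methyl-5-oxo-6-(prop-2-en-1-yl)cyclohex-3-en-1-yl acetate | C=CC[C@]1(C)C(=O)C=CC[C@@H]1OC(C)=O | intermediate
22 | (1S,6S)-4-(hydroxymethyl)-6-methyl-5-oxo-6-(prop-2-en-1-yl)cyclohex-3-en-1-yl acetate | C=CC[C@]1(C)C(=O)C(CO)=CC[C@@H]1OC(C)=O | intermediate
23 | (1S,6S)-4-{[(tert-butyldimethylsilyl)oxy]methyl}-6-methyl-5-oxo-6-(prop-2-en-1-yl)cyclohex-3-en-1-yl acetate | C=CC[C@]1(C)C(=O)C(CO[Si](C)(C)C(C)(C)C)=CC[C@@H]1OC(C)=O | intermediate
24 | 4-{[(tert-butyldimethylsilyl)oxy]methyl}-5-hydroxy-6-methyl-6-(prop-2-en-1-yl)cyclohex-3-en-1-yl acetate, hydroxyl, allyl and acetate all cis | C=CC[C@]1(C)[C@H](O)C(CO[Si](C)(C)C(C)(C)C)=CC[C@@H]1OC(C)=O | intermediate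
25 | 3-oxobutanoate (acetoacetate) ester of 24 at the C17 hydroxyl | C=CC[C@]1(C)[C@H](OC(=O)CC(C)=O)C(CO[Si](C)(C)C(C)(C)C)=CC[C@@H]1OC(C)=O | intermediate
26 | 2-acetyl-2-(ring C20)acetic acid from the [3,3]-shift of 25 (β-keto acid, alkene at C17=C18) | C=CC[C@]1(C)C=C(CO[Si](C)(C)C(C)(C)C)[C@H](C(C(C)=O)C(=O)O)C[C@@H]1OC(C)=O | intermediate
27 | 4-{[(tert-butyldimethylsilyl)oxy]methyl}-2-methyl-5-(2-oxopropyl)-2-(prop-2-en-1-yl)cyclohex-3-en-1-yl acetate, oxopropyl, allyl and acetate all cis | C=CC[C@]1(C)C=C(CO[Si](C)(C)C(C)(C)C)[C@H](CC(C)=O)C[C@@H]1OC(C)=O | intermediate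
28 | as 27 with the side chain reduced to (2R)-2-hydroxypropyl | C=CC[C@]1(C)C=C(CO[Si](C)(C)C(C)(C)C)[C@H](C[C@@H](C)O)C[C@@H]1OC(C)=O | intermediate
29 | as 28 with the side-chain hydroxyl as its tert-butyldimethylsilyl ether | C=CC[C@]1(C)C=C(CO[Si](C)(C)C(C)(C)C)[C@H](C[C@@H](C)O[Si](C)(C)C(C)(C)C)C[C@@H]1OC(C)=O | intermediate
30 | cyclohex-3-en-1-ol from 29 after acetate removal | C=CC[C@]1(C)C=C(CO[Si](C)(C)C(C)(C)C)[C@H](C[C@@H](C)O[Si](C)(C)C(C)(C)C)C[C@@H]1O | intermediate
31 | (2R,5R)-4-{[(tert-butyldimethylsilyl)oxy]methyl}-5-[(2R)-2-[(tert-butyldimethylsilyl)oxy]propyl]-2-methyl-2-(prop-2-en-1-yl)cyclohex-3-en-1-one | C=CC[C@]1(C)C=C(CO[Si](C)(C)C(C)(C)C)[C@H](C[C@@H](C)O[Si](C)(C)C(C)(C)C)CC1=O | intermediate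
32 | 1-(decalinyl)prop-2-yn-1-ol from 16 and acetylene (C29 epimers) | C#CC(O)[C@@]1(C)[C@@H]2CC[C@H](C)C[C@H]2C=C[C@H]1[C@H](C)C=C | intermediate
33 | but-2-yne-1,4-diol joining C30 of the decalin (secondary carbinol C29, epimers) to the cyclohexene (tertiary carbinol C25, alkyne cis to the C15 methyl) | C=CC[C@]1(C)C=C(CO[Si](C)(C)C(C)(C)C)[C@H](C[C@@H](C)O[Si](C)(C)C(C)(C)C)C[C@@]1(O)C#CC(O)[C@@]3(C)[C@@H]4CC[C@H](C)C[C@H]4C=C[C@H]3[C@H](C)C=C | intermediate
34 | γ-hydroxy ynone (C29 ketone, C25 tertiary alcohol) | C=CC[C@]1(C)C=C(CO[Si](C)(C)C(C)(C)C)[C@H](C[C@@H](C)O[Si](C)(C)C(C)(C)C)C[C@@]1(O)C#CC(=O)[C@@]3(C)[C@@H]4CC[C@H](C)C[C@H]4C=C[C@H]3[C@H](C)C=C | intermediate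
35 | spiro (Z)-4-(2-oxo-2-decalinylethylidene)-1,3-dioxolan-2-one (alkylidene carbonate) | C=CC[C@]1(C)C=C(CO[Si](C)(C)C(C)(C)C)[C@H](C[C@@H](C)O[Si](C)(C)C(C)(C)C)C[C@]15OC(=O)O/C5=C\C(=O)[C@@]3(C)[C@@H]4CC[C@H](C)C[C@H]4C=C[C@H]3[C@H](C)C=C | intermediate
36 | 3-(decalinylcarbonyl)-4-hydroxy spirotetronic acid bearing the allyl and butenyl groups (open diene) | C=CC[C@]1(C)C=C(CO[Si](C)(C)C(C)(C)C)[C@H](C[C@@H](C)O[Si](C)(C)C(C)(C)C)C[C@]15OC(=O)C(=C5O)C(=O)[C@@]3(C)[C@@H]4CC[C@H](C)C[C@H]4C=C[C@H]3[C@H](C)C=C | intermediate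
37 | bis(tert-butyldimethylsilyl) ether of the target (macrocycle closed) | C[C@H]1CC[C@@H]2[C@H](C=C[C@H]3[C@H](C)/C=C/C[C@]4(C)C=C(CO[Si](C)(C)C(C)(C)C)[C@H](C[C@@H](C)O[Si](C)(C)C(C)(C)C)C[C@]45OC(=O)C(=C5O)C(=O)[C@@]23C)C1 | intermediate
38 | maklamicin (CNP0189906.1) | C[C@H]1CC[C@@H]2[C@H](C=C[C@H]3[C@H](C)/C=C/C[C@]4(C)C=C(CO)[C@H](C[C@@H](C)O)C[C@]45OC(=O)C(=C5O)C(=O)[C@@]23C)C1 | target

## Step count and risks

Total steps: 30 (13 for the decalin aldehyde 16, 12 for the cyclohexenone 31, 5 from the union to the target).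
Longest linear sequence: 17 steps (17 → 31 in steps 14–25, then steps 26–30).

Apart from the three steps below, the weaker points are the facial selectivity of step 10 (a separable mixture is expected), the catalyst control in step 9 and the mono-methylenation in step 13.

**Step 26, the fragment union.** The risks are enolisation of the hindered ketone and the face selectivity at C25. The fallback makes the same bond in the reverse order, with a small nucleophile on the ketone first. It sets out from ketone 31 and uses aldehyde 16. LiC≡CSiMe3 with CeCl3 in THF at −78 °C adds to 31 to give the silylalkynyl carbinol F1. K2CO3 in MeOH then gives the terminal alkynyl carbinol F2, whose C25 configuration can be checked before the decalin is committed. The O,C-dianion of F2 (2 equiv n-BuLi, THF, −78 °C) adds to the aldehyde of 16 and the route is rejoined at diol 33.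

**Step 28, the CO2 cascade to the acyl tetronic acid.** The risk is that the hindered tertiary alkoxide does not hold CO2 long enough to cyclise. The fallback sets out from ynone 34 and puts the carbonate on covalently. Boc2O with DMAP (or LiN(SiMe3)2 then Boc2O) gives the tert-butyl carbonate F3. Ph3PAuNTf2 (5 mol %, CH2Cl2, rt) then closes it 5-exo-dig with loss of isobutene to the alkylidene carbonate 35, which is now isolated. DBU in MeCN effects the O-to-C acyl shift and the route is rejoined at 36.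

**Step 29, the ring-closing metathesis.** The risks are ring strain, the E/Z ratio and the free tetronic acid. The fallback fixes the olefin geometry intermolecularly and closes the ring at C27–C29 instead. It sets out from ketone 31 and aldehyde 16.
- LiC≡CCO2Me (methyl propiolate, LiN(i-Pr)2, THF, −78 °C) adds to 31 to give the hydroxy ynoate F4.
- NaOMe in MeOH (conjugate addition, lactonisation) converts it into the methyl spirotetronate F5.
- Cross-metathesis of the allyl group of F5 (type 1 olefin) with the α-branched vinyl group of 16 (type 2 olefin), using the second-generation Hoveyda–Grubbs catalyst, gives the E-alkene aldehyde F6.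
- LiN(i-Pr)2 in THF at −78 °C under high dilution lithiates C27 of the methyl tetronate, which adds to the aldehyde to give the macrocyclic carbinol F7.
- Dess–Martin oxidation gives the acyl methyl tetronate F8.
- LiCl in DMSO at 50 °C removes the O-methyl group and the route is rejoined at 37.

Further compounds
F1 | step 26 | tertiary (trimethylsilyl)ethynyl carbinol from 31 | C=CC[C@]1(C)C=C(CO[Si](C)(C)C(C)(C)C)[C@H](C[C@@H](C)O[Si](C)(C)C(C)(C)C)C[C@@]1(O)C#C[Si](C)(C)C
F2 | step 26 | tertiary ethynyl carbinol from 31 | C=CC[C@]1(C)C=C(CO[Si](C)(C)C(C)(C)C)[C@H](C[C@@H](C)O[Si](C)(C)C(C)(C)C)C[C@@]1(O)C#C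
F3 | step 28 | tert-butyl carbonate of the tertiary alcohol of 34 | C=CC[C@]1(C)C=C(CO[Si](C)(C)C(C)(C)C)[C@H](C[C@@H](C)O[Si](C)(C)C(C)(C)C)C[C@@]1(OC(=O)OC(C)(C)C)C#CC(=O)[C@@]3(C)[C@@H]4CC[C@H](C)C[C@H]4C=C[C@H]3[C@H](C)C=C
F4 | step 29 | methyl 3-(1-hydroxycyclohexenyl)propiolate from 31 | C=CC[C@]1(C)C=C(CO[Si](C)(C)C(C)(C)C)[C@H](C[C@@H](C)O[Si](C)(C)C(C)(C)C)C[C@@]1(O)C#CC(=O)OC
F5 | step 29 | 4-methoxy spirobutenolide (methyl spirotetronate) from F4 | C=CC[C@]1(C)C=C(CO[Si](C)(C)C(C)(C)C)[C@H](C[C@@H](C)O[Si](C)(C)C(C)(C)C)C[C@]15OC(=O)C=C5OC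
F6 | step 29 | cross-metathesis product of F5 and 16 (E C12=C13, free aldehyde) | O=C[C@@]1(C)[C@@H]2CC[C@H](C)C[C@H]2C=C[C@H]1[C@H](C)/C=C/C[C@]3(C)C=C(CO[Si](C)(C)C(C)(C)C)[C@H](C[C@@H](C)O[Si](C)(C)C(C)(C)C)C[C@]35OC(=O)C=C5OC
F7 | step 29 | macrocyclic C29 carbinol of the methyl tetronate (C29 epimers) | C[C@H]1CC[C@@H]2[C@H](C=C[C@H]3[C@H](C)/C=C/C[C@]4(C)C=C(CO[Si](C)(C)C(C)(C)C)[C@H](C[C@@H](C)O[Si](C)(C)C(C)(C)C)C[C@]45OC(=O)C(=C5OC)C(O)[C@@]23C)C1
F8 | step 29 | macrocyclic 3-acyl O-methyl tetronate | C[C@H]1CC[C@@H]2[C@H](C=C[C@H]3[C@H](C)/C=C/C[C@]4(C)C=C(CO[Si](C)(C)C(C)(C)C)[C@H](C[C@@H](C)O[Si](C)(C)C(C)(C)C)C[C@]45OC(=O)C(=C5OC)C(=O)[C@@]23C)C1
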